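**Retrosynthetic overview** (ring A = benzo ring of the chroman, ring B = 4-hydroxyphenyl on C2, ring C = pyran ring, ring D = acylphloroglucinol on C4)
1. The target comes from its tetrabenzyl ether (three on ring D, one on O7) by neutral hydrogenolysis; rings A, B and D are bought as arenes and ring C is the only ring formed, in the last C–O bond-forming step.
2. Ring C is cut at O1–C2. The strategy rests on C2 being benzylic to ring B and para to the ring B hydroxyl, so O1–C2 can form and reopen through a para-quinone methide while C4, which carries ring D, is not touched.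
3. The precursor is a (3S)-1,3,3-triarylpropyl acetate (either carbinol epimer) with silyl ethers on the ring A ortho oxygen and on the ring B oxygen; fluoride unmasks both and starts the closure.
4. The acetate comes from the corresponding ketone, whose C4–ring A bond and C4 configuration are set by rhodium/chiral diene 1,4-addition of a ring A boronic acid to a ring D/ring B chalcone.
5. The chalcone comes from acylated, formylated, benzylated phloroglucinol and silylated 4'-hydroxyacetophenone; the boronic acid comes from 4-bromoresorcinol.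

Key step: step 14

Remark: the sense of induction of the diene ligand in step 11 is assumed to follow its behaviour with 2-cyclohexenone (aryl delivered to the α-re face of the enone); if the first run shows the opposite sense, the (S,S)-ligand is used and nothing else changes.

**Step 1**
Reactants: 1 9-phenylnonanoic acid
Product: 2 9-phenylnonanoyl chloride
Conditions: (COCl)2, DMF (cat.), CH2Cl2, 0 °C → rt; evaporate
Reagents that add atoms: oxalyl chloride, ClC(=O)C(=O)Cl
Why: Acid chloride formation through the chloroiminium species made from DMF and oxalyl chloride, to which the remote phenyl ring is inert.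

**Step 2**
Reactants: 2 9-phenylnonanoyl chloride; 3 phloroglucinol
Product: 4 9-phenyl-1-(2,4,6-trihydroxyphenyl)nonan-1-one
Conditions: AlCl3 (3.5 equiv), PhNO2/CH2Cl2, 0 → 40 °C; ice/aq HCl
Reagents that add atoms: none
Why: Friedel–Crafts C-acylation of phloroglucinol, which is far more nucleophilic than the terminal phenyl ring and is deactivated against a second acylation by the first acyl group.

**Step 3**
Reactants: 4 9-phenyl-1-(2,4,6-trihydroxyphenyl)nonan-1-one
Product: 6 2,4,6-trihydroxy-3-(9-phenylnonanoyl)benzaldehyde, via aryl iminium chloride 5 (not isolated)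
Conditions: POCl3 (1.2 equiv), DMF (1.5 equiv), EtOAc, 0 °C → rt; then H2O, 60 °C
Reagents that add atoms: N,N-dimethylformamide, CN(C)C=O; water, O
Why: Vilsmeier–Haack formylation at one of the two equivalent free ring positions, after which the iminium substituent deactivates the ring against a second formylation until it is hydrolysed to the aldehyde.

**Step 4**
Reactants: 6 2,4,6-trihydroxy-3-(9-phenylnonanoyl)benzaldehyde
Product: 7 2,4,6-tris(benzyloxy)-3-(9-phenylnonanoyl)benzaldehyde
Conditions: BnBr (4 equiv), K2CO3 (5 equiv), DMF, 60 °C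
Reagents that add atoms: benzyl bromide, BrCc1ccccc1
Why: Williamson ether synthesis in a dipolar aprotic solvent, where the two carbonyl groups lower the carbon nucleophilicity of the phenoxides so that O-benzylation should prevail and warming drives alkylation of the chelated hydroxyls.

**Step 5**
Reactants: 8 4'-hydroxyacetophenone
Product: 9 1-[4-(triisopropylsilyloxy)phenyl]ethan-1-one
Conditions: iPr3SiCl, imidazole, DMF, rt
Reagents that add atoms: chlorotri(propan-2-yl)silane, CC(C)[Si](Cl)(C(C)C)C(C)C
Why: Imidazole-promoted silylation of the phenol, the triisopropylsilyl group being chosen because a 4-acylphenyl silyl ether has to survive the aqueous base of step 11 and is still removed by fluoride in step 14.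

**Step 6**
Reactants: 9 1-[4-(triisopropylsilyloxy)phenyl]ethan-1-one; 7 2,4,6-tris(benzyloxy)-3-(9-phenylnonanoyl)benzaldehyde
Product: 11 racemic β-hydroxy ketone (aldol adduct of 9 and 7), via lithium enolate 10 (not isolated)
Conditions: LiN(iPr)2 (LDA), THF, −78 °C; then 7, −78 °C; aq NH4Cl at −78 °C
Reagents that add atoms: none
Why: Directed aldol addition in which the preformed lithium enolate of the methyl ketone adds to the aldehyde at low temperature faster than it can exchange a proton with, or add to, the shielded ring D ketone; the new carbinol centre is racemic and is removed in step 7.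

**Step 7**
Reactants: 11 racemic β-hydroxy ketone
Product: 13 (E)-chalcone, via mesylate 12 (not isolated)
Conditions: MeSO2Cl, Et3N, CH2Cl2, 0 °C → rt
Reagents that add atoms: none
Why: Mesylation followed by base-induced β-elimination, which should give the conjugated enone as the more stable E isomer.

**Step 8**
Reactants: 14 4-bromoresorcinol
Product: 15 5-(benzyloxy)-2-bromophenol
Conditions: BnBr (1.0 equiv), K2CO3 (1.1 equiv), acetone, 50 °C; chromatography
Reagents that add atoms: benzyl bromide, BrCc1ccccc1
Why: Williamson mono-alkylation that should favour the hydroxyl para to bromine, since the other hydroxyl is flanked by bromine and its phenoxide is the less nucleophilic one; the regioisomer and the bis-ether are removed by chromatography.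

**Step 9**
Reactants: 15 5-(benzyloxy)-2-bromophenol
Product: 16 [5-(benzyloxy)-2-bromophenoxy](tert-butyl)dimethylsilane
Conditions: tBuMe2SiCl, imidazole, DMF, rt
Reagents that add atoms: tert-butyl(chloro)dimethylsilane, CC(C)(C)[Si](C)(C)Cl
Why: Imidazole-promoted silylation of the remaining phenol, which places a fluoride-labile group on the oxygen that becomes O1.

**Step 10**
Reactants: 16 [5-(benzyloxy)-2-bromophenoxy](tert-butyl)dimethylsilane
Product: 19 [4-(benzyloxy)-2-(tert-butyldimethylsilyloxy)phenyl]boronic acid, via aryllithium 17 (not isolated), via lithium triisopropyl arylborate 18 (not isolated)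
Conditions: B(OiPr)3 (1.5 equiv), then n-BuLi (1.1 equiv), toluene/THF 4:1, −78 → −20 °C; aq NH4Cl
Reagents that add atoms: triisopropyl borate, CC(C)OB(OC(C)C)OC(C)C; water, O
Why: Bromine–lithium exchange with the borate already present, so that the aryllithium is trapped as the ate complex before the ortho silyl group can migrate from oxygen to carbon, followed by mild hydrolysis that leaves the silyl ether in place.

**Step 11**
Reactants: 13 (E)-chalcone; 19 [4-(benzyloxy)-2-(tert-butyldimethylsilyloxy)phenyl]boronic acid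
Product: 20 (3S)-1,3,3-triarylpropan-1-one
Conditions: [RhCl(C2H4)2]2 (2.5 mol%), (R,R)-Ph-bod* [(1R,4R)-2,5-diphenylbicyclo[2.2.2]octa-2,5-diene] (5.5 mol%), 19 (2.5 equiv), aq K3PO4 (0.5 equiv), 1,4-dioxane/H2O 10:1, 50 °C
Reagents that add atoms: none
Why: Hayashi–Miyaura rhodium-catalysed asymmetric 1,4-addition, in which the aryl group passes from boron to the diene-bound rhodium, the enone inserts into the aryl–rhodium bond and water releases the ketone; the C2-symmetric diene lets the enone bind only through the face on which its carbonyl avoids a ligand phenyl group, so ring A is delivered to the re face of C-β of the (E)-enone and the new centre, the future C4, is formed as 3S.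

**Step 12**
Reactants: 20 (3S)-1,3,3-triarylpropan-1-one
Product: 21 (3S)-1,3,3-triarylpropan-1-ol as both C1 epimers
Conditions: NaBH4 (1 equiv), THF/MeOH 4:1, −20 → 0 °C, followed by HPLC
Reagents that add atoms: none
Why: Borohydride reduction of the ring B aryl ketone, which is open to attack, whereas the ring D ketone lies between two ortho benzyloxy groups and should react far more slowly at low temperature; the new carbinol centre is formed without control and is erased in step 14.

**Step 13**
Reactants: 21 (3S)-1,3,3-triarylpropan-1-ol as both C1 epimers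
Product: 22 (3S)-1,3,3-triarylpropyl acetate as both C1 epimers
Conditions: Ac2O, pyridine, DMAP (cat.), CH2Cl2, 0 °C → rt; chromatography on Et3N-deactivated silica
Reagents that add atoms: acetic anhydride, CC(=O)OC(C)=O
Why: DMAP-catalysed acylation of the secondary benzylic alcohol, which installs the leaving group for the 1,6-elimination and tolerates both silyl ethers.

**Step 14**
Reactants: 22 (3S)-1,3,3-triarylpropyl acetate as both C1 epimers
Product: 26 (2S,4S)-tetrabenzyl flavan bearing the free ring B phenol, via diphenol acetate 23 (not isolated), via para-quinone methide 24 (not isolated), via trans epimer 25 (not isolated)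
Conditions: Bu4NF (3 equiv), THF (high dilution), 0 °C → 40 °C until the epimer ratio is constant; aq NH4Cl
Reagents that add atoms: none
Why: Fluoride cleaves the ring A tert-butyldimethylsilyl ether and then the slower ring B triisopropylsilyl ether to give 23, whose ring B phenoxide expels acetate in a 1,6-elimination to the planar para-quinone methide 24, in which both acetate epimers have merged, and the ring A phenoxide adds to the exocyclic methide carbon to form O1–C2. The closest known reaction type is the fluoride- or base-triggered generation of para-quinone methides from 4-silyloxybenzyl esters with intramolecular oxa-1,6-addition of a phenol. Ring C closes in a 6-exo-trig mode through a chair-like transition state. C2 is controlled by the fixed C4 centre: the adduct still carries the ring B phenoxide, so O1–C2 reopens to 24 and recloses until the mixture rests in the more stable epimer, and because the two ortho benzyloxy groups of ring D hold H4 in the plane of ring D (allylic 1,3-strain), ring D should be comfortable only pseudo-equatorial, which together with an equatorial ring B means the 2,4-cis (2S,4S) chroman 26 and not its trans epimer 25. The step needs O-closure by ring A alone and an intact C4: every ring D oxygen is benzylated, ring A is unmasked before the methide forms so that closure should outrun tautomerisation of 24 to a styrene, and no acid is present that could ionise the C4–ring D bond.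

**Step 15**
Reactants: 26 (2S,4S)-tetrabenzyl flavan bearing the free ring B phenol
Product: 27 1-{2,4,6-trihydroxy-3-[(2S,4S)-7-hydroxy-2-(4-hydroxyphenyl)-3,4-dihydro-2H-chromen-4-yl]phenyl}-9-phenylnonan-1-one
Conditions: H2 (1 atm), 10% Pd/C, EtOAc/MeOH 1:1, rt
Reagents that add atoms: none
Why: Heterogeneous hydrogenolysis of the four benzyl aryl ethers under neutral conditions, which should leave the C2–O1 ring ether, the hindered aryl ketone and both stereocentres untouched if the reaction is stopped once debenzylation is complete.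

**Compound list**
1 | 9-phenylnonanoic acid | O=C(O)CCCCCCCCc1ccccc1 | starting material
2 | 9-phenylnonanoyl chloride | O=C(Cl)CCCCCCCCc1ccccc1 | intermediate
3 | phloroglucinol (benzene-1,3,5-triol) | Oc1cc(O)cc(O)c1 | starting material
4 | 9-phenyl-1-(2,4,6-trihydroxyphenyl)nonan-1-one | O=C(CCCCCCCCc1ccccc1)c1c(O)cc(O)cc1O | intermediate
5 | dimethyl{[2,4,6-trihydroxy-3-(9-phenylnonanoyl)phenyl]methylidene}ammonium chloride | C[N+](C)=Cc1c(O)cc(O)c(C(=O)CCCCCCCCc2ccccc2)c1O.[Cl-] | intermediate
6 | 2,4,6-trihydroxy-3-(9-phenylnonanoyl)benzaldehyde | O=Cc1c(O)cc(O)c(C(=O)CCCCCCCCc2ccccc2)c1O | intermediate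
7 | 2,4,6-tris(benzyloxy)-3-(9-phenylnonanoyl)benzaldehyde | O=Cc1c(OCc2ccccc2)cc(OCc2ccccc2)c(C(=O)CCCCCCCCc2ccccc2)c1OCc1ccccc1 | intermediate
8 | 4'-hydroxyacetophenone | CC(=O)c1ccc(O)cc1 | starting material
9 | 1-[4-(triisopropylsilyloxy)phenyl]ethan-1-one | CC(=O)c1ccc(O[Si](C(C)C)(C(C)C)C(C)C)cc1 | intermediate
10 | lithium 1-[4-(triisopropylsilyloxy)phenyl]ethen-1-olate | [Li+].[O-]C(=C)c1ccc(O[Si](C(C)C)(C(C)C)C(C)C)cc1 | intermediate
11 | racemic 3-hydroxy-1-[4-(triisopropylsilyloxy)phenyl]-3-[2,4,6-tris(benzyloxy)-3-(9-phenylnonanoyl)phenyl]propan-1-one | O=C(CC(O)c1c(OCc2ccccc2)cc(OCc2ccccc2)c(C(=O)CCCCCCCCc2ccccc2)c1OCc1ccccc1)c1ccc(O[Si](C(C)C)(C(C)C)C(C)C)cc1 | intermediate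
12 | racemic 3-oxo-3-[4-(triisopropylsilyloxy)phenyl]-1-[2,4,6-tris(benzyloxy)-3-(9-phenylnonanoyl)phenyl]propyl methanesulfonate | O=C(CC(OS(C)(=O)=O)c1c(OCc2ccccc2)cc(OCc2ccccc2)c(C(=O)CCCCCCCCc2ccccc2)c1OCc1ccccc1)c1ccc(O[Si](C(C)C)(C(C)C)C(C)C)cc1 | intermediate
13 | (E)-1-[4-(triisopropylsilyloxy)phenyl]-3-[2,4,6-tris(benzyloxy)-3-(9-phenylnonanoyl)phenyl]prop-2-en-1-one | O=C(/C=C/c1c(OCc2ccccc2)cc(OCc2ccccc2)c(C(=O)CCCCCCCCc2ccccc2)c1OCc1ccccc1)c1ccc(O[Si](C(C)C)(C(C)C)C(C)C)cc1 | intermediate
14 | 4-bromoresorcinol (4-bromobenzene-1,3-diol) | Oc1ccc(Br)c(O)c1 | starting material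
15 | 5-(benzyloxy)-2-bromophenol | Oc1cc(OCc2ccccc2)ccc1Br | intermediate
16 | [5-(benzyloxy)-2-bromophenoxy](tert-butyl)dimethylsilane | CC(C)(C)[Si](C)(C)Oc1cc(OCc2ccccc2)ccc1Br | intermediate
17 | [4-(benzyloxy)-2-(tert-butyldimethylsilyloxy)phenyl]lithium | [Li]c1ccc(OCc2ccccc2)cc1O[Si](C)(C)C(C)(C)C | intermediate
18 | lithium [4-(benzyloxy)-2-(tert-butyldimethylsilyloxy)phenyl]tri(propan-2-yloxy)borate | [Li+].CC(C)O[B-](OC(C)C)(OC(C)C)c1ccc(OCc2ccccc2)cc1O[Si](C)(C)C(C)(C)C | intermediate
19 | [4-(benzyloxy)-2-(tert-butyldimethylsilyloxy)phenyl]boronic acid | OB(O)c1ccc(OCc2ccccc2)cc1O[Si](C)(C)C(C)(C)C | intermediate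
20 | (3S)-3-[4-(benzyloxy)-2-(tert-butyldimethylsilyloxy)phenyl]-1-[4-(triisopropylsilyloxy)phenyl]-3-[2,4,6-tris(benzyloxy)-3-(9-phenylnonanoyl)phenyl]propan-1-one | O=C(CCCCCCCCc1ccccc1)c1c(OCc2ccccc2)cc(OCc2ccccc2)c([C@@H](CC(=O)c2ccc(O[Si](C(C)C)(C(C)C)C(C)C)cc2)c2ccc(OCc3ccccc3)cc2O[Si](C)(C)C(C)(C)C)c1OCc1ccccc1 | intermediate
21 | (3S)-3-[4-(benzyloxy)-2-(tert-butyldimethylsilyloxy)phenyl]-1-[4-(triisopropylsilyloxy)phenyl]-3-[2,4,6-tris(benzyloxy)-3-(9-phenylnonanoyl)phenyl]propan-1-ol, both C1 epimers | O=C(CCCCCCCCc1ccccc1)c1c(OCc2ccccc2)cc(OCc2ccccc2)c([C@@H](CC(O)c2ccc(O[Si](C(C)C)(C(C)C)C(C)C)cc2)c2ccc(OCc3ccccc3)cc2O[Si](C)(C)C(C)(C)C)c1OCc1ccccc1 | intermediate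
22 | (3S)-3-[4-(benzyloxy)-2-(tert-butyldimethylsilyloxy)phenyl]-1-[4-(triisopropylsilyloxy)phenyl]-3-[2,4,6-tris(benzyloxy)-3-(9-phenylnonanoyl)phenyl]propyl acetate, both C1 epimers | O=C(CCCCCCCCc1ccccc1)c1c(OCc2ccccc2)cc(OCc2ccccc2)c([C@@H](CC(OC(C)=O)c2ccc(O[Si](C(C)C)(C(C)C)C(C)C)cc2)c2ccc(OCc3ccccc3)cc2O[Si](C)(C)C(C)(C)C)c1OCc1ccccc1 | intermediate
23 | (3S)-3-[4-(benzyloxy)-2-hydroxyphenyl]-1-(4-hydroxyphenyl)-3-[2,4,6-tris(benzyloxy)-3-(9-phenylnonanoyl)phenyl]propyl acetate, both C1 epimers, present as its phenoxides | O=C(CCCCCCCCc1ccccc1)c1c(OCc2ccccc2)cc(OCc2ccccc2)c([C@@H](CC(OC(C)=O)c2ccc(O)cc2)c2ccc(OCc3ccccc3)cc2O)c1OCc1ccccc1 | intermediate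
24 | 4-{(3S)-3-[4-(benzyloxy)-2-hydroxyphenyl]-3-[2,4,6-tris(benzyloxy)-3-(9-phenylnonanoyl)phenyl]propylidene}cyclohexa-2,5-dien-1-one | O=C(CCCCCCCCc1ccccc1)c1c(OCc2ccccc2)cc(OCc2ccccc2)c([C@@H](CC=C2C=CC(=O)C=C2)c2ccc(OCc3ccccc3)cc2O)c1OCc1ccccc1 | intermediate
25 | 1-{2,4,6-tris(benzyloxy)-3-[(2R,4S)-7-(benzyloxy)-2-(4-hydroxyphenyl)-3,4-dihydro-2H-chromen-4-yl]phenyl}-9-phenylnonan-1-one (2,4-trans) | O=C(CCCCCCCCc1ccccc1)c1c(OCc2ccccc2)cc(OCc2ccccc2)c([C@H]2C[C@H](c3ccc(O)cc3)Oc3cc(OCc4ccccc4)ccc32)c1OCc1ccccc1 | intermediate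
26 | 1-{2,4,6-tris(benzyloxy)-3-[(2S,4S)-7-(benzyloxy)-2-(4-hydroxyphenyl)-3,4-dihydro-2H-chromen-4-yl]phenyl}-9-phenylnonan-1-one (2,4-cis) | O=C(CCCCCCCCc1ccccc1)c1c(OCc2ccccc2)cc(OCc2ccccc2)c([C@H]2C[C@@H](c3ccc(O)cc3)Oc3cc(OCc4ccccc4)ccc32)c1OCc1ccccc1 | intermediate
27 | 1-{2,4,6-trihydroxy-3-[(2S,4S)-7-hydroxy-2-(4-hydroxyphenyl)-3,4-dihydro-2H-chromen-4-yl]phenyl}-9-phenylnonan-1-one | O=C(CCCCCCCCc1ccccc1)c1c(O)cc(O)c([C@H]2C[C@@H](c3ccc(O)cc3)Oc3cc(O)ccc32)c1O | target

**Step count**
Total: 15 steps. Longest linear sequence: 11 steps (steps 1, 2, 3, 4, 6, 7, 11, 12, 13, 14, 15).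

**Steps most likely to fail**

Step 11. Carbometalation at a β-carbon screened by the two ortho benzyloxy groups of ring D, by an aryl–rhodium species that itself carries an ortho silyloxy group, may be slower than protodeboronation of 19 and base-induced silyl loss. The enantioface discrimination may also erode at the temperature needed. The fallback sets out from 16 and 13 and comes back at 20. Bromide 16 is converted with Mg (LiCl, THF) into [4-(benzyloxy)-2-(tert-butyldimethylsilyloxy)phenyl]magnesium bromide F1. F1 is added to 13 under CuBr·SMe2 catalysis (THF, −40 °C) to give the racemic 1,3,3-triarylpropan-1-one F2. Preparative chromatography on a chiral stationary phase then delivers 20 and sets aside its (3R)-enantiomer F3. This exchanges the catalytic asymmetric arylation for an organocopper 1,4-addition, which tolerates crowding better, followed by resolution.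

Step 14. The C2 equilibrium may not lie far enough on the cis side, and during the time needed to reach it the quinone methide may drain away by tautomerisation to a styrene or by intermolecular trapping. The fallback sets out from 20 and comes back at 27. It gives up the equilibration and sets C2 by hydrogen delivery. Ketone 20 is desilylated with Bu4NF buffered with AcOH (THF, 0 °C) to the (3S)-hydroxy ketone F4, which rests in equilibrium with its cyclic hemiketal, the 2-hydroxyflavan F5. Pyridinium tosylate in toluene over 4 Å molecular sieves at 60 °C dehydrates this to the (4S)-2,4-diaryl-4H-chromene F6. Hydrogenation of F6 (H2, 10% Pd/C, EtOAc/MeOH, rt) should add hydrogen to the C2=C3 enol ether from the face away from ring D, giving the 2,4-cis chroman, and remove the four benzyl groups in the same operation to give 27.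

Step 12. The steric screening of the ring D ketone may not separate the two reduction rates well enough, leading to over-reduction to a diol. The fallback sets out from 20 and comes back at 21. The stoichiometric hydride is replaced by catalytic transfer hydrogenation with RuCl(p-cymene)[(S,S)-TsDPEN] in HCO2H/Et3N 5:2 at rt. This outer-sphere catalyst does not accept aryl ketones with two ortho substituents, so the selectivity comes from the substrate scope of the catalyst and not from a rate difference. It gives 21 as a single carbinol epimer; which epimer is immaterial, because step 14 erases that centre.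

**Further compounds**
F1 | step 11 | [4-(benzyloxy)-2-(tert-butyldimethylsilyloxy)phenyl]magnesium bromide | Br[Mg]c1ccc(OCc2ccccc2)cc1O[Si](C)(C)C(C)(C)C
F2 | step 11 | racemic 3-[4-(benzyloxy)-2-(tert-butyldimethylsilyloxy)phenyl]-1-[4-(triisopropylsilyloxy)phenyl]-3-[2,4,6-tris(benzyloxy)-3-(9-phenylnonanoyl)phenyl]propan-1-one | O=C(CCCCCCCCc1ccccc1)c1c(OCc2ccccc2)cc(OCc2ccccc2)c(C(CC(=O)c2ccc(O[Si](C(C)C)(C(C)C)C(C)C)cc2)c2ccc(OCc3ccccc3)cc2O[Si](C)(C)C(C)(C)C)c1OCc1ccccc1
F3 | step 11 | (3R)-enantiomer of 20 | O=C(CCCCCCCCc1ccccc1)c1c(OCc2ccccc2)cc(OCc2ccccc2)c([C@H](CC(=O)c2ccc(O[Si](C(C)C)(C(C)C)C(C)C)cc2)c2ccc(OCc3ccccc3)cc2O[Si](C)(C)C(C)(C)C)c1OCc1ccccc1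
F4 | step 14 | (3S)-3-[4-(benzyloxy)-2-hydroxyphenyl]-1-(4-hydroxyphenyl)-3-[2,4,6-tris(benzyloxy)-3-(9-phenylnonanoyl)phenyl]propan-1-one | O=C(CCCCCCCCc1ccccc1)c1c(OCc2ccccc2)cc(OCc2ccccc2)c([C@@H](CC(=O)c2ccc(O)cc2)c2ccc(OCc3ccccc3)cc2O)c1OCc1ccccc1
F5 | step 14 | 1-{2,4,6-tris(benzyloxy)-3-[(4S)-7-(benzyloxy)-2-hydroxy-2-(4-hydroxyphenyl)-3,4-dihydro-2H-chromen-4-yl]phenyl}-9-phenylnonan-1-one, both C2 epimers | O=C(CCCCCCCCc1ccccc1)c1c(OCc2ccccc2)cc(OCc2ccccc2)c([C@H]2CC(O)(c3ccc(O)cc3)Oc3cc(OCc4ccccc4)ccc32)c1OCc1ccccc1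
F6 | step 14 | 1-{2,4,6-tris(benzyloxy)-3-[(4S)-7-(benzyloxy)-2-(4-hydroxyphenyl)-4H-chromen-4-yl]phenyl}-9-phenylnonan-1-one | O=C(CCCCCCCCc1ccccc1)c1c(OCc2ccccc2)cc(OCc2ccccc2)c([C@H]2C=C(c3ccc(O)cc3)Oc3cc(OCc4ccccc4)ccc32)c1OCc1ccccc1
F0 | step 12 | none | none
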